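**Assumption (one line):** the vanadium epoxidation of (S)-linalool gives the (2R,3S) terminal epoxide as the major diastereomer; the minor one gives the cis-epoxy alcohol after Payne rearrangement and is removed by chromatography. The phenol is carried as its acetate through the bromonium steps to avoid chroman formation and arene bromination.

**Retrosynthesis**
1. Target ⇒ K2CO3/MeOH deacetylation of the phenol-acetate macrolactone.
2. Macrolactone ⇒ one electrochemical Br⁺ cascade on an acyclic polyene acid: 6-endo bromonium cyclization builds the cyclohexene ring (quaternary C–Me, C–Br, tetrasubstituted alkene), then macro-bromolactonization of the prenyl terminus closes the 15-membered tertiary ester and sets the second C–Br.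
3. Polyene acid ⇒ cross-metathesis of a methallyl epoxide (from (S)-linalool by V-epoxidation, Payne rearrangement, and Cu-catalysed Grignard displacement) with an aryl-diene acid.
4. The aryl-diene acid ⇒ Ni-electroreductive aryl–allyl coupling. Ring order: cyclohexene first, macrocycle second.

---

**Step 1**
Reactants: 1 (S)-linalool
Product: 2 (2R,3S)-1,2-epoxy-3,7-dimethyloct-6-en-3-ol
Conditions: VO(acac)2 (2 mol %), TBHP (1.1 equiv), CH2Cl2, 0 °C→rt
Reagents that add atoms: tert-butyl hydroperoxide, CC(C)(C)OO (oxygen atom)
Why: The tertiary allylic alkoxide directs V(V)-peroxide (Sharpless–Michaelson hydroxyl-directed epoxidation) to the vinyl group over the prenyl alkene, and the existing C3 (S) centre biases the new C2 centre.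

**Step 2**
Reactants: 2
Product: 3 (2S,3S)-2,3-epoxy-3,7-dimethyloct-6-en-1-ol
Conditions: 0.5 M NaOH (aq)/t-BuOH, 25 °C, 12 h
Reagents that add atoms: none
Why: Payne rearrangement moves the epoxide to the more substituted 2,3-position, which is favoured thermodynamically. Attack of the C3 oxygen inverts C2 (R→S) while C3 is retained, giving the trans-epoxide with both centres as in the target.

**Step 3**
Reactants: 3
Product: 4 (2S,3S)-2,3-epoxy-3,7-dimethyloct-6-en-1-yl tosylate
Conditions: TsCl, Et3N, DMAP (cat.), CH2Cl2, 0 °C
Reagents that add atoms: p-toluenesulfonyl chloride, Cc1ccc(cc1)S(=O)(=O)Cl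
Why: Standard sulfonylation of a primary alcohol activates C1 for SN2 without touching the stereocentres.

**Step 4**
Reactants: 4
Product: 5 (2S,3S)-2-(2-methylallyl)-3-methyl-3-(4-methylpent-3-en-1-yl)oxirane
Conditions: CH2=C(Me)MgBr (1.5 equiv), CuI (10 mol %), THF, −30→0 °C
Reagents that add atoms: isopropenylmagnesium bromide, CC(=C)[Mg]Br
Why: Copper-catalysed Grignard SN2 displacement of a primary sulfonate forms the C8–C7 (n–γ) bond at the unhindered carbon and leaves the epoxide stereocentres untouched.

**Step 5**
Reactants: 6 hex-5-en-2-one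
Product: 7 ethyl (2E)-3-methylhepta-2,6-dienoate
Conditions: (EtO)2P(O)CH2CO2Et, NaH, THF, 0 °C→rt
Reagents that add atoms: triethyl phosphonoacetate, CCOC(=O)CP(=O)(OCC)OCC
Why: Horner–Wadsworth–Emmons olefination of a methyl ketone gives the E-trisubstituted enoate (about 9:1), and the minor Z isomer is removed by chromatography.

**Step 6**
Reactants: 7
Product: 8 (2E)-3-methylhepta-2,6-dien-1-ol
Conditions: DIBAL-H (2.3 equiv), CH2Cl2, −78 °C
Reagents that add atoms: none
Why: DIBAL reduces the ester to the allylic alcohol and leaves the terminal and trisubstituted alkenes intact.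

**Step 7**
Reactants: 8
Product: 9 (2E)-3-methylhepta-2,6-dien-1-yl acetate
Conditions: Ac2O, Et3N, DMAP (cat.), CH2Cl2, 0 °C
Reagents that add atoms: acetic anhydride, CC(=O)OC(C)=O
Why: Acetylation makes the allylic leaving group for the Ni coupling.

**Step 8**
Reactants: 10 3-bromo-4-hydroxybenzoic acid
Product: 11 4-acetoxy-3-bromobenzoic acid
Conditions: Ac2O, pyridine, rt; aqueous workup (hydrolyses the mixed anhydride)
Reagents that add atoms: acetic anhydride, CC(=O)OC(C)=O
Why: Selective phenol acetylation masks the phenol against arene bromination and chroman closure in the later Br⁺ step.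

**Step 9**
Reactants: 9 allylic acetate; 11 aryl bromide
Product: 12 4-acetoxy-3-[(2E)-3-methylhepta-2,6-dien-1-yl]benzoic acid
Conditions: NiBr2·diglyme (10 mol %), 4,4′-di-tert-butylbipyridine (10 mol %), DMF, nBu4NBF4, undivided cell, Zn(+)/carbon(−), 5 mA, rt
Reagents that add atoms: none
Why: Electroreductive Ni cross-electrophile coupling (aryl bromide with a π-allyl-Ni species) joins the aryl carbon to the unhindered allyl terminus, giving the linear E product and forming the benzylic bond.

**Step 10**
Reactants: 5 methallyl epoxide; 12 aryl diene acid (3 equiv)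
Product: 13 4-acetoxy-3-{(2E,6E)-3,7-dimethyl-8-[(2S,3S)-3-methyl-3-(4-methylpent-3-en-1-yl)oxiran-2-yl]octa-2,6-dien-1-yl}benzoic acid
Conditions: Hoveyda–Grubbs II (5 mol %), 1,4-benzoquinone (10 mol %), CH2Cl2 (0.05 M), 40 °C, 16 h
Reagents that add atoms: none (ethylene is lost)
Why: Cross-metathesis of the 1,1-disubstituted methallyl alkene with the terminal vinyl forms the E-trisubstituted δ=γ alkene, and the prenyl and C2=C3 alkenes are too hindered to react.

**Step 11**
Reactants: 13
Product: 14 O-acetyl macrolactone (acetate of the target)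
Conditions: nBu4NBr (8 equiv), nBu4NBF4 (0.05 M), 2,6-lutidine (2 equiv), MeCN/HFIP 9:1, 2 mM substrate, undivided cell, graphite(+)/Pt(−), 0.5 mA, 0 °C, 4.2 F/mol
Reagents that add atoms: tetrabutylammonium bromide, CCCC[N+](CCCC)(CCCC)CCCC.[Br-] (two Br atoms)
Why: Proposed new method: anodic oxidation of Br⁻ gives Br⁺ equivalents; the first forms a bromonium on the δ=γ olefin, which the α=β olefin captures 6-endo through a chair transition state (anti addition, Br equatorial and cis to the axial Me). Proton loss then gives the tetrasubstituted alkene, and ring-A facial selectivity is biased by the (S,S)-epoxide, with the minor diastereomer removed chromatographically. A second Br⁺ at the prenyl olefin is captured by the tethered carboxylate at the tertiary carbon (Markovnikov), closing the 15-membered ester and setting the C–Br centre by macrocyclic conformation. Cathodic H2 evolution keeps the medium acid-free for the epoxide; the closest known reactions are bromonium-initiated polyene cyclization and electrochemical bromolactonization.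

**Step 12**
Reactants: 14
Product: 15 target
Conditions: K2CO3 (0.3 equiv), MeOH/THF 1:1, 0 °C, 30 min
Reagents that add atoms: none
Why: Base-catalysed methanolysis removes the unhindered aryl acetate, while the hindered tertiary ester, epoxide and secondary bromides survive.

---

**Compound list**

| No. | Name | SMILES | Role |
|---|---|---|---|
| 1 | (S)-(+)-linalool | CC(C)=CCC[C@](C)(O)C=C | starting material |
| 2 | (2R,3S)-1,2-epoxy-3,7-dimethyloct-6-en-3-ol | CC(C)=CCC[C@](C)(O)[C@H]1CO1 | intermediate |
| 3 | (2S,3S)-2,3-epoxy-3,7-dimethyloct-6-en-1-ol | CC(C)=CCC[C@]1(C)O[C@H]1CO | intermediate |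
| 4 | epoxy tosylate of 3 | CC(C)=CCC[C@]1(C)O[C@H]1COS(=O)(=O)c1ccc(C)cc1 | intermediate |
| 5 | (2S,3S)-2-(2-methylallyl)-3-methyl-3-(4-methylpent-3-enyl)oxirane | CC(C)=CCC[C@]1(C)O[C@H]1CC(C)=C | intermediate |
| 6 | hex-5-en-2-one | CC(=O)CCC=C | starting material |
| 7 | ethyl (2E)-3-methylhepta-2,6-dienoate | CCOC(=O)/C=C(\C)CCC=C | intermediate |
| 8 | (2E)-3-methylhepta-2,6-dien-1-ol | OC/C=C(\C)CCC=C | intermediate |
| 9 | (2E)-3-methylhepta-2,6-dienyl acetate | CC(=O)OC/C=C(\C)CCC=C | intermediate |
| 10 | 3-bromo-4-hydroxybenzoic acid | OC(=O)c1ccc(O)c(Br)c1 | starting material |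
| 11 | 4-acetoxy-3-bromobenzoic acid | OC(=O)c1ccc(OC(C)=O)c(Br)c1 | intermediate |
| 12 | 4-acetoxy-3-[(2E)-3-methylhepta-2,6-dienyl]benzoic acid | OC(=O)c1ccc(OC(C)=O)c(c1)C/C=C(\C)CCC=C | intermediate |
| 13 | acyclic polyene epoxy acid (metathesis product) | CC(C)=CCC[C@]1(C)O[C@H]1C/C(C)=C/CC/C(C)=C/Cc1cc(C(=O)O)ccc1OC(C)=O | intermediate |
| 14 | O-acetyl macrolactone | CC1=C2Cc3cc(ccc3OC(C)=O)C(=O)OC(C)(C)[C@H](Br)CC[C@]3(C)O[C@H]3C[C@]2(C)[C@@H](Br)CC1 | intermediate |
| 15 | target (CID46880797) | CC1=C2Cc3cc(ccc3O)C(=O)OC(C)(C)[C@H](Br)CC[C@]3(C)O[C@H]3C[C@]2(C)[C@@H](Br)CC1 | target |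

**Total steps:** 12
**Longest linear sequence:** 7 (linalool → 2 → 3 → 4 → 5 → 13 → 14 → 15 via steps 1–4, 10, 11, 12; the aryl branch, steps 5, 6, 7, 9, 10, 11, 12, is also 7)

**Three steps most likely to fail**
1. **Step 11 (new electrochemical Br⁺ cascade).** Chemoselectivity among the alkenes, the diastereoselectivity at γ, δ and h, and macrolactone closure at the tertiary carbon are all uncertain.
   - Fallback (known chemistry): do it stepwise. First a Snyder-type bromonium polyene cyclization of 13 (Et2SBr·SbCl5Br), then NBS/H2O bromohydrin formation at the prenyl end, then Yamaguchi macrolactonization of the tertiary alcohol.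
2. **Step 10 (cross-metathesis).** The 1,1-disubstituted alkene is a poor partner, homodimerization of 12 competes, and the free acid may slow the catalyst.
   - Fallback: skip the metathesis. Treat tosylate 4 with lithium acetylide to give the terminal alkyne, then Zr-catalysed methylalumination and I2 quench to the (E)-alkenyl iodide. Negishi-couple this with the alkylzinc of the bromide analogue of 12, then carry on to the cascade.
3. **Step 1 (vanadium epoxidation).** Vinyl versus prenyl chemoselectivity and the C2 diastereoselectivity are both uncertain, and this step also sets the trans-epoxide stereochemistry after Payne rearrangement.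
   - Fallback: buy commercial (2S,3S)-2,3-epoxygeraniol in place of 3 and proceed from step 3.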